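**Plan**

Notation: u1 is the 5,7-dihydroxy-4'-methoxyflavone half, bonded through its C6. u2 is the 5,4'-dihydroxy-7-methoxyflavone half, bonded through its C8 (flavone numbering, rings A, C, B).
Cuts: first the two O-benzyl bonds on u2 (O5, O4'). Then u1-C5–C6 and u1-C7–C8 together, which takes ring A of u1 apart. Then u2-C8–CH2, u2-C8–I, O–Bn and O7–Me, back to apigenin. The u1 pyranone is cut at C4–C4a and O1–C2, back to methyl acetoacetate and an arylpropiolic acid.
Enabling feature: ring A of u1 is a resorcinol fused to ring C through the adjacent carbons C4a and C8a, with oxygen on C5 and C7 and the aryl group on C6. C8 is therefore a latent methyl on C8a, C5 a latent ester on C4a, and C6–C7 a latent arylacetic ester. The crowded 6,8''-axis is thus laid down as an unhindered CH2–aryl bond before ring A exists.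
Forward order: ring C of u1, carrying ring B, is made first as a 4-pyranone. u2 is taken with all three rings from apigenin and gains a CH2CO2Me arm at C8. Ring A of u1 is closed last between the two fragments, and debenzylation ends the route.
Stereochemistry: the target has no stereocentre and its structure fixes no axial configuration, so nothing has to be controlled.

Key step: step 8

Assumption: the 6,8''-biaryl axis may be configurationally stable but is undefined in the target structure, so the route is planned for the racemate.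

**Step 1**
Reactants: 1 3-(4-methoxyphenyl)propiolic acid
Product: 2 3-(4-methoxyphenyl)propioloyl chloride
Conditions: (COCl)2, DMF (cat.), CH2Cl2, 0 °C → rt; evaporate, use crude
Reagents that add atoms: oxalyl chloride, O=C(Cl)C(=O)Cl
Why: Acid chloride formation through the chloroiminium species from oxalyl chloride and DMF is mild enough to leave the aryl alkyne untouched.

**Step 2**
Reactants: 2 3-(4-methoxyphenyl)propioloyl chloride; 3 methyl acetoacetate
Product: 5 methyl 6-(4-methoxyphenyl)-2-methyl-4-oxo-4H-pyran-3-carboxylate, via C-acylated ynone 4 (not isolated)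
Conditions: 3, MgCl2, pyridine, CH2Cl2, 0 °C, then 2, 0 °C → rt; 1 M HCl wash; crude 4, p-TsOH·H2O (10 mol %), toluene, 80 °C
Reagents that add atoms: none
Why: Soft enolisation gives the magnesium chelate of 3, which undergoes C-acylation by 2, and the acetyl enol oxygen of 4 then adds 6-endo-dig to the acid-activated ynone, whose beta carbon is stabilised by the 4-methoxyphenyl group (the classical acetoacetate/arylpropioloyl chloride synthesis of 4-pyranones).

**Step 3**
Reactants: 6 apigenin
Product: 7 genkwanin (5-hydroxy-2-(4-hydroxyphenyl)-7-methoxy-4H-chromen-4-one)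
Conditions: MeI (1.05 equiv), K2CO3 (1.1 equiv), DMF, rt
Reagents that add atoms: iodomethane, CI
Why: In this base-limited Williamson etherification the 7-OH, para to C4a and hence a vinylogous acid of C4=O, is the most acidic phenol and the 5-OH is tied up in a hydrogen bond to C4=O, so O7 should be alkylated ahead of O4'.

**Step 4**
Reactants: 7 genkwanin
Product: 8 5-(benzyloxy)-2-[4-(benzyloxy)phenyl]-7-methoxy-4H-chromen-4-one
Conditions: BnBr (3 equiv), K2CO3 (4 equiv), DMF, 80 °C
Reagents that add atoms: benzyl bromide, BrCc1ccccc1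
Why: Williamson etherification with excess reagent and heat, which are needed to break the O5–H···O=C4 chelate once O4' has reacted.

**Step 5**
Reactants: 8 5-(benzyloxy)-2-[4-(benzyloxy)phenyl]-7-methoxy-4H-chromen-4-one
Product: 9 5-(benzyloxy)-2-[4-(benzyloxy)phenyl]-8-iodo-7-methoxy-4H-chromen-4-one
Conditions: NIS (1.05 equiv), CF3CO2H (cat.), CH2Cl2–MeCN, 0 °C → rt
Reagents that add atoms: N-iodosuccinimide, O=C1CCC(=O)N1I
Why: Electrophilic aromatic iodination of fully O-alkylated 5,7-dioxygenated flavones goes to C8, which is para to O5 and has only one freely rotating alkoxy neighbour, whereas C6 sits between OBn and OMe, and C3 and ring B are far less electron-rich.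

**Step 6**
Reactants: 10 methyl bromoacetate
Product: 11 bromo(2-methoxy-2-oxoethyl)zinc, kept as a titrated THF solution
Conditions: Zn dust (activated with Me3SiCl), THF, 40 °C
Reagents that add atoms: zinc, [Zn]
Why: Oxidative insertion of activated zinc into the alpha-bromo ester (Reformatsky reagent formation) gives a solution of the zinc enolate that can be stored and dosed.

**Step 7**
Reactants: 9 5-(benzyloxy)-2-[4-(benzyloxy)phenyl]-8-iodo-7-methoxy-4H-chromen-4-one; 11 bromo(2-methoxy-2-oxoethyl)zinc
Product: 12 methyl 2-{5-(benzyloxy)-2-[4-(benzyloxy)phenyl]-7-methoxy-4-oxo-4H-chromen-8-yl}acetate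
Conditions: 11 (2 equiv), Pd2(dba)3 (2.5 mol %), XPhos (10 mol %), THF, 65 °C
Reagents that add atoms: none
Why: In this Negishi-type alpha-arylation of a Reformatsky reagent, oxidative addition of zerovalent palladium to the aryl iodide, transmetalation and reductive elimination driven by the bulky biaryl phosphine form u2-C8–CH2 under nearly neutral conditions that spare the flavone carbonyl and the benzyl ethers.

**Step 8**
Reactants: 5 methyl 6-(4-methoxyphenyl)-2-methyl-4-oxo-4H-pyran-3-carboxylate; 12 methyl 2-{5-(benzyloxy)-2-[4-(benzyloxy)phenyl]-7-methoxy-4-oxo-4H-chromen-8-yl}acetate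
Product: 14 5-(benzyloxy)-2-[4-(benzyloxy)phenyl]-8-[5,7-dihydroxy-2-(4-methoxyphenyl)-4-oxo-4H-chromen-6-yl]-7-methoxy-4H-chromen-4-one, via side-chain ketone 13 (not isolated)
Conditions: 5 (2.0 equiv), LiN(SiMe3)2 (2.0 equiv), THF, −78 °C; 12, −78 °C → rt; LiN(SiMe3)2 (2.0 equiv), 0 → 40 °C; AcOH, 0 °C
Reagents that add atoms: none
Why: Proposed new method: LiN(SiMe3)2 first removes a proton from the C2-methyl group of 5, the gamma position of a vinylogous beta-keto ester and the most acidic C–H present, and the resulting dienolate attacks the still neutral ester carbonyl of 12, expelling methoxide and forming u1-C7–C8 in the enolate of ketone 13. The second charge of base deprotonates the benzylic CH2 (future u1-C6) of 13, and this carbanion attacks the adjacent pyranone ester in a Dieckmann step that forms u1-C5–C6, after which loss of methoxide and enolisation give the aromatic 5,7-bis(phenoxide) of 14 as an irreversible sink. The closest known reaction type is the toluate-anion Claisen/Dieckmann benzannulation of the Staunton–Weinreb family, which converts an ortho-methyl aryl ester and a second ester into a 1,3-dihydroxyarene, and the side-chain acylation of 2-methyl-4-pyranone anions is its heterocyclic relative; new here is a 2-methyl-4-pyranone-3-carboxylate serving as donor and acceptor at once. Ring A of u1 closes in a 6-(enolendo)-exo-trig mode, favoured by the Baldwin rules. No stereocentre is created, and the hindered 6,8''-axis appears only when C6 becomes sp2 and is formed as a racemate. The step needs carbonyl attack over conjugate attack and C- over O-closure: staged base keeps 12 un-enolised while the first bond forms, the silylamide is too weak and too bulky to metalate C3–H of either pyranone ring or to add to it, additions at the pyranone carbons next to oxygen and closure through oxygen are reversible under the liberated methoxide whereas C-closure ends in aromatisation, and the neighbouring methyl and ester on ring C allow the aryl group to end only on u1-C6.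

**Step 9**
Reactants: 14 5-(benzyloxy)-2-[4-(benzyloxy)phenyl]-8-[5,7-dihydroxy-2-(4-methoxyphenyl)-4-oxo-4H-chromen-6-yl]-7-methoxy-4H-chromen-4-one
Product: 15 8-[5,7-dihydroxy-2-(4-methoxyphenyl)-4-oxo-4H-chromen-6-yl]-5-hydroxy-2-(4-hydroxyphenyl)-7-methoxy-4H-chromen-4-one (target)
Conditions: H2 (1 atm), Pd/C (10 wt %), THF–MeOH, rt
Reagents that add atoms: none
Why: Catalytic hydrogenolysis removes both aryl benzyl ethers under neutral conditions, so the methyl ethers and the conjugated C2=C3 bonds persist and no Wessely–Moser-type opening and reclosure of ring C can move the axis from u1-C6 to u1-C8.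

**Compound list**

1 | 3-(4-methoxyphenyl)propiolic acid | COc1ccc(cc1)C#CC(=O)O | starting material
2 | 3-(4-methoxyphenyl)propioloyl chloride | COc1ccc(cc1)C#CC(=O)Cl | intermediate
3 | methyl acetoacetate | COC(=O)CC(C)=O | starting material
4 | methyl 2-acetyl-5-(4-methoxyphenyl)-3-oxopent-4-ynoate (drawn in the keto form) | COC(=O)C(C(C)=O)C(=O)C#Cc1ccc(OC)cc1 | intermediate
5 | methyl 6-(4-methoxyphenyl)-2-methyl-4-oxo-4H-pyran-3-carboxylate | COC(=O)c1c(C)oc(-c2ccc(OC)cc2)cc1=O | intermediate
6 | apigenin | O=c1cc(-c2ccc(O)cc2)oc2cc(O)cc(O)c12 | starting material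
7 | genkwanin, 5-hydroxy-2-(4-hydroxyphenyl)-7-methoxy-4H-chromen-4-one | COc1cc(O)c2c(=O)cc(-c3ccc(O)cc3)oc2c1 | intermediate
8 | 5-(benzyloxy)-2-[4-(benzyloxy)phenyl]-7-methoxy-4H-chromen-4-one | COc1cc(OCc2ccccc2)c2c(=O)cc(-c3ccc(OCc4ccccc4)cc3)oc2c1 | intermediate
9 | 5-(benzyloxy)-2-[4-(benzyloxy)phenyl]-8-iodo-7-methoxy-4H-chromen-4-one | COc1cc(OCc2ccccc2)c2c(=O)cc(-c3ccc(OCc4ccccc4)cc3)oc2c1I | intermediate
10 | methyl bromoacetate | COC(=O)CBr | starting material
11 | bromo(2-methoxy-2-oxoethyl)zinc | COC(=O)C[Zn]Br | intermediate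
12 | methyl 2-{5-(benzyloxy)-2-[4-(benzyloxy)phenyl]-7-methoxy-4-oxo-4H-chromen-8-yl}acetate | COC(=O)Cc1c(OC)cc(OCc2ccccc2)c2c(=O)cc(-c3ccc(OCc4ccccc4)cc3)oc12 | intermediate
13 | methyl 2-(3-{5-(benzyloxy)-2-[4-(benzyloxy)phenyl]-7-methoxy-4-oxo-4H-chromen-8-yl}-2-oxopropyl)-6-(4-methoxyphenyl)-4-oxo-4H-pyran-3-carboxylate | COC(=O)c1c(CC(=O)Cc2c(OC)cc(OCc3ccccc3)c3c(=O)cc(-c4ccc(OCc5ccccc5)cc4)oc23)oc(-c2ccc(OC)cc2)cc1=O | intermediate
14 | 5-(benzyloxy)-2-[4-(benzyloxy)phenyl]-8-[5,7-dihydroxy-2-(4-methoxyphenyl)-4-oxo-4H-chromen-6-yl]-7-methoxy-4H-chromen-4-one | COc1ccc(cc1)-c1cc(=O)c2c(O)c(-c3c(OC)cc(OCc4ccccc4)c4c(=O)cc(-c5ccc(OCc6ccccc6)cc5)oc34)c(O)cc2o1 | intermediate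
15 | 8-[5,7-dihydroxy-2-(4-methoxyphenyl)-4-oxo-4H-chromen-6-yl]-5-hydroxy-2-(4-hydroxyphenyl)-7-methoxy-4H-chromen-4-one | COc1ccc(-c2cc(=O)c3c(O)c(-c4c(OC)cc(O)c5c(=O)cc(-c6ccc(O)cc6)oc45)c(O)cc3o2)cc1 | target

**Step count**

Total step count: 9.
Longest linear sequence: 6 steps from apigenin (steps 3, 4, 5, 7, 8, 9).

**Steps most likely to fail**

**Step 8.**
- What may go wrong: the stabilised pyranone dienolate may attack the methyl ester too slowly. Proton transfer to the arylacetate, self-condensation of either ester, conjugate addition to or opening of a pyranone ring, or closure through the enolate oxygen could then take over.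
- Fallback: it uses known chemistry and makes the axis directly by cross-coupling. It sets out from 9 and comes back to the route at 15.
- Miyaura borylation of 9 (B2pin2, PdCl2(dppf), KOAc, dioxane, 90 °C) should give the u2 8-pinacolboronate F1.
- Commercial acacetin is benzylated at its acidic 7-OH (BnBr, K2CO3, acetone, reflux) to 7-O-benzylacacetin F2. This is iodinated ortho to the free chelated 5-OH (benzyltrimethylammonium dichloroiodate, CaCO3, CH2Cl2–MeOH, rt) to 7-O-benzyl-6-iodoacacetin F3. Benzylation at O5 (BnBr, K2CO3, DMF, 80 °C) then gives 5,7-di-O-benzyl-6-iodoacacetin F4.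
- Suzuki–Miyaura coupling of the boronate with the iodide (Pd(OAc)2, SPhos, K3PO4, toluene–H2O, 100 °C) should give the tetra-O-benzyl biflavone F5. Hydrogenolysis under the conditions of step 9 leads to 15.

**Step 7.**
- What may go wrong: transmetalation and reductive elimination may be slow at the electron-rich arylpalladium centre, which carries two ortho oxygen substituents. Protodeiodination could then outrun C–C bond formation.
- Fallback: it brings in a three-carbon arm and trims it oxidatively. It sets out from 9 and comes back at 12.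
- Stille coupling with allyltributylstannane (Pd(PPh3)4, DMF, 90 °C), a reaction established for 8-iodoflavones, should give the 8-allylflavone F6.
- Lemieux–Johnson cleavage (OsO4 cat., NaIO4, 2,6-lutidine, dioxane–H2O) gives the flavon-8-ylacetaldehyde F7.
- Pinnick oxidation (NaClO2, NaH2PO4, 2-methyl-2-butene, t-BuOH–H2O) gives the flavon-8-ylacetic acid F8. Esterification (MeI, K2CO3, DMF, rt) gives 12.

**Step 2.**
- What may go wrong: the ynoyl chloride may be lost through conjugate addition of pyridine or chloride. Acylation may occur on oxygen instead of carbon, or ring closure may run 5-exo-dig instead of 6-endo-dig.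
- Fallback: it works one oxidation level lower. It sets out from 3 and comes back at 5.
- The magnesium chelate of 3 (MgCl2, pyridine, CH2Cl2, 0 °C → rt) is C-acylated with commercial (E)-4-methoxycinnamoyl chloride to the cinnamoyl acetoacetate F9.
- Heating with I2 (cat.) in DMSO at 110 °C, the conditions that turn 2'-hydroxychalcones into flavones, should close the ring by 6-endo-trig oxa-Michael addition to the racemic dihydropyranone F10. The same flask dehydrogenates it to 5.

**Further compounds**

F1 | step 8 | 5-(benzyloxy)-2-[4-(benzyloxy)phenyl]-7-methoxy-8-(4,4,5,5-tetramethyl-1,3,2-dioxaborolan-2-yl)-4H-chromen-4-one | COc1cc(OCc2ccccc2)c2c(=O)cc(-c3ccc(OCc4ccccc4)cc3)oc2c1B1OC(C)(C)C(C)(C)O1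
F2 | step 8 | 7-(benzyloxy)-5-hydroxy-2-(4-methoxyphenyl)-4H-chromen-4-one | COc1ccc(cc1)-c1cc(=O)c2c(O)cc(OCc3ccccc3)cc2o1
F3 | step 8 | 7-(benzyloxy)-5-hydroxy-6-iodo-2-(4-methoxyphenyl)-4H-chromen-4-one | COc1ccc(cc1)-c1cc(=O)c2c(O)c(I)c(OCc3ccccc3)cc2o1
F4 | step 8 | 5,7-bis(benzyloxy)-6-iodo-2-(4-methoxyphenyl)-4H-chromen-4-one | COc1ccc(cc1)-c1cc(=O)c2c(OCc3ccccc3)c(I)c(OCc3ccccc3)cc2o1
F5 | step 8 | 5-(benzyloxy)-2-[4-(benzyloxy)phenyl]-8-[5,7-bis(benzyloxy)-2-(4-methoxyphenyl)-4-oxo-4H-chromen-6-yl]-7-methoxy-4H-chromen-4-one | COc1ccc(cc1)-c1cc(=O)c2c(OCc3ccccc3)c(-c3c(OC)cc(OCc4ccccc4)c4c(=O)cc(-c5ccc(OCc6ccccc6)cc5)oc34)c(OCc3ccccc3)cc2o1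
F6 | step 7 | 8-allyl-5-(benzyloxy)-2-[4-(benzyloxy)phenyl]-7-methoxy-4H-chromen-4-one | C=CCc1c(OC)cc(OCc2ccccc2)c2c(=O)cc(-c3ccc(OCc4ccccc4)cc3)oc12
F7 | step 7 | 2-{5-(benzyloxy)-2-[4-(benzyloxy)phenyl]-7-methoxy-4-oxo-4H-chromen-8-yl}acetaldehyde | O=CCc1c(OC)cc(OCc2ccccc2)c2c(=O)cc(-c3ccc(OCc4ccccc4)cc3)oc12
F8 | step 7 | 2-{5-(benzyloxy)-2-[4-(benzyloxy)phenyl]-7-methoxy-4-oxo-4H-chromen-8-yl}acetic acid | OC(=O)Cc1c(OC)cc(OCc2ccccc2)c2c(=O)cc(-c3ccc(OCc4ccccc4)cc3)oc12
F9 | step 2 | methyl (E)-2-acetyl-5-(4-methoxyphenyl)-3-oxopent-4-enoate | COC(=O)C(C(C)=O)C(=O)/C=C/c1ccc(OC)cc1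
F10 | step 2 | methyl 6-(4-methoxyphenyl)-2-methyl-4-oxo-5,6-dihydro-4H-pyran-3-carboxylate (racemic) | COC(=O)C1=C(C)OC(CC1=O)c1ccc(OC)cc1
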